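**Retrosynthetic overview**

1. Evelynin is read as an oxidised phloroglucinol ether; quinone ring locants used below: C1 (carbonyl between the two methoxy carbons), C2 (OMe), C3 (side chain), C4 (carbonyl), C5 (H), C6 (OMe).
2. Endgame, backwards: aryl ketone ⇐ acid-catalysed hydration of an aryl alkyne; C2–OMe ⇐ O-methylation of a 2-hydroxyquinone; C1=O ⇐ Teuber oxidation of a 2-substituted 5-methoxyresorcinol at the CH para to the C4 hydroxyl.
3. Key disconnection: the resorcinol ring is cut at C3–C4 and C1–C6 into a methyl ketone (C1–C2–C3, side chain on C3) and methyl 3,3-dimethoxyacrylate (C4–C5–C6); both bonds are made in one pot by enolate addition–elimination followed by Claisen closure.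
4. Enabling feature: the ring oxygens on C2, C4 and C6 alternate with C3, C5 and C1, so C4–C5–C6 is a malonate-level double electrophile and C1–C2–C3 an acetone-type double nucleophile; the C1 carbonyl, para to the C4 oxygen, is added by oxidation once the ring exists.
5. Ring order: the 3,4-dimethoxyphenyl ring is bought and the quinone ring is the only ring formed (step 3); the side-chain ketone travels as an aryl alkyne (Sonogashira, step 1) so that no 1,5-diketone is exposed to base.

Key step: step 3

**Route**

Step 1
Reactants: 1 hex-5-yn-2-one; 2 4-iodo-1,2-dimethoxybenzene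
Product: 3 6-(3,4-dimethoxyphenyl)hex-5-yn-2-one
Conditions: PdCl2(PPh3)2 (2 mol%), CuI (4 mol%), Et3N, THF, 23 °C
Reagents that add atoms: none
Why: Sonogashira coupling of a terminal alkyne with an electron-rich aryl iodide; the methyl ketone is inert here and the internal aryl alkyne formed is a base-stable latent form of the side-chain aryl ketone.

Step 2
Reactants: 4 ethyl 3,3-diethoxyprop-2-enoate
Product: 5 methyl 3,3-dimethoxyprop-2-enoate
Conditions: NaOMe (10 mol%), MeOH (solvent), 50 °C, evaporate and recharge once; distil
Reagents that add atoms: methanol, CO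
Why: Methoxide-catalysed transesterification together with addition–elimination exchange of both alkoxy groups at the ketene acetal carbon; the excess of methanol and removal of ethanol should drive all three positions to methoxy.

Step 3
Reactants: 3 6-(3,4-dimethoxyphenyl)hex-5-yn-2-one; 5 methyl 3,3-dimethoxyprop-2-enoate
Product: 8 2-[3-(3,4-dimethoxyphenyl)prop-2-yn-1-yl]-5-methoxybenzene-1,3-diol, via kinetic lithium enolate 6 (not isolated), via open-chain keto enoate 7 (not isolated)
Conditions: LiN(i-Pr)2 (LDA, 3.3 equiv), THF, −78 °C; then 5 (1.2 equiv), DMPU, −78 to 0 °C; 1 M HCl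
Reagents that add atoms: none
Why: Proposed new method: LDA removes a methyl proton of 3 under kinetic control to give enolate 6, whose carbon adds to the ketene acetal carbon of 5 and expels methoxide (addition–elimination), giving keto enoate 7 and with it the future C1–C6 bond. The excess LDA converts 7 into its dianion, whose methylene carbanion (future C3) attacks the ester carbonyl (future C4) in a Claisen closure; loss of the second methoxide and enolisation give the aromatic resorcinolate as an irreversible sink. The closest known reactions are the addition–elimination of ketone enolates on push–pull ketene dithioacetals (2-pyranone synthesis), the Claisen cyclisation of 3,5-dioxoalkanoate polyanions to phloroglucinols, and the methoxide-induced conversion of 4-methoxy-6-methyl-2-pyranone into phloroglucinol monomethyl ether. The benzene ring is the only ring closed, by a 6-exo-trig acyl substitution for which the (E)-geometry of 7 (chain carbon cis to the ester) is the reactive one, and no stereocentre is formed. The step needs methyl rather than methylene enolisation (secured by kinetic deprotonation at −78 °C), attack at the acetal carbon rather than the ester carbonyl (the ester is the deactivated end of a vinylogous carbonate and the acetal carbon carries the leaving groups), and C- rather than O-acylation in the closure (the carbanion of the dianion at low temperature; O-acylation would give a 2-pyranone). The internal aryl alkyne offers no competing acidic or electrophilic site, which is why the side-chain ketone is carried in this form.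

Step 4
Reactants: 8 2-[3-(3,4-dimethoxyphenyl)prop-2-yn-1-yl]-5-methoxybenzene-1,3-diol
Product: 9 3-[3-(3,4-dimethoxyphenyl)prop-2-yn-1-yl]-2-hydroxy-6-methoxycyclohexa-2,5-diene-1,4-dione
Conditions: (KSO3)2NO (Fremy's salt, 2.5 equiv), KH2PO4, H2O/acetone, 0 to 23 °C; acidify to pH 2
Reagents that add atoms: Fremy's salt (potassium nitrosodisulfonate), [K+].[K+].[O]N(S(=O)(=O)[O-])S(=O)(=O)[O-]
Why: Teuber oxidation, in which two equivalents of the nitroxyl radical turn a phenol with a free para position into the para-quinone with the new oxygen coming from the reagent; the two CH positions of 8 are equivalent by symmetry, so one hydroxyquinone should result and the second hydroxyl is left as a vinylogous acid.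

Step 5
Reactants: 9 3-[3-(3,4-dimethoxyphenyl)prop-2-yn-1-yl]-2-hydroxy-6-methoxycyclohexa-2,5-diene-1,4-dione
Product: 10 3-[3-(3,4-dimethoxyphenyl)prop-2-yn-1-yl]-2,6-dimethoxycyclohexa-2,5-diene-1,4-dione
Conditions: MeI, K2CO3, DMF, 23 °C
Reagents that add atoms: iodomethane, CI
Why: Williamson-type O-methylation of the vinylogous carboxylic acid of the 2-hydroxyquinone; C3 is already substituted, so C-methylation is excluded, and the mild base at room temperature should spare the propargylic methylene on the quinone.

Step 6
Reactants: 10 3-[3-(3,4-dimethoxyphenyl)prop-2-yn-1-yl]-2,6-dimethoxycyclohexa-2,5-diene-1,4-dione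
Product: 11 evelynin
Conditions: TfOH (20 mol%), H2O (3 equiv), CF3CH2OH, 40 °C
Reagents that add atoms: water, O
Why: Brønsted acid-catalysed Markovnikov hydration of an aryl alkyne: protonation at the alkyne carbon next to the methylene gives a vinyl cation stabilised by the para-methoxy group, so water (or the neighbouring quinone carbonyl, whose cyclic adduct water reopens) delivers oxygen only to the aryl-bearing carbon, and tautomerisation gives the aryl ketone.

**Compound list**

1 | hex-5-yn-2-one | CC(=O)CCC#C | starting material
2 | 4-iodo-1,2-dimethoxybenzene | COc1ccc(I)cc1OC | starting material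
3 | 6-(3,4-dimethoxyphenyl)hex-5-yn-2-one | CC(=O)CCC#Cc1ccc(OC)c(OC)c1 | intermediate
4 | ethyl 3,3-diethoxyprop-2-enoate (ethyl 3,3-diethoxyacrylate) | CCOC(=O)C=C(OCC)OCC | starting material
5 | methyl 3,3-dimethoxyprop-2-enoate (methyl 3,3-dimethoxyacrylate) | COC(=O)C=C(OC)OC | intermediate
6 | lithium 6-(3,4-dimethoxyphenyl)hex-1-en-5-yn-2-olate (kinetic enolate of 3) | [Li+].[O-]C(=C)CCC#Cc1ccc(OC)c(OC)c1 | intermediate (not isolated)
7 | methyl (2E)-9-(3,4-dimethoxyphenyl)-3-methoxy-5-oxonon-2-en-8-ynoate | COC(=O)/C=C(/OC)CC(=O)CCC#Cc1ccc(OC)c(OC)c1 | intermediate (not isolated)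
8 | 2-[3-(3,4-dimethoxyphenyl)prop-2-yn-1-yl]-5-methoxybenzene-1,3-diol | COc1cc(O)c(CC#Cc2ccc(OC)c(OC)c2)c(O)c1 | intermediate
9 | 3-[3-(3,4-dimethoxyphenyl)prop-2-yn-1-yl]-2-hydroxy-6-methoxycyclohexa-2,5-diene-1,4-dione | COC1=CC(=O)C(CC#Cc2ccc(OC)c(OC)c2)=C(O)C1=O | intermediate
10 | 3-[3-(3,4-dimethoxyphenyl)prop-2-yn-1-yl]-2,6-dimethoxycyclohexa-2,5-diene-1,4-dione | COC1=CC(=O)C(CC#Cc2ccc(OC)c(OC)c2)=C(OC)C1=O | intermediate
11 | evelynin, 3-[3-(3,4-dimethoxyphenyl)-3-oxopropyl]-2,6-dimethoxycyclohexa-2,5-diene-1,4-dione | COC1=CC(=O)C(CCC(=O)c2ccc(OC)c(OC)c2)=C(OC)C1=O | target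

**Step count and risks**

Total step count: 6. Longest linear sequence: 5 steps (steps 1, 3, 4, 5, 6; step 2 is a one-step side branch).

Steps most likely to fail:

1. Step 3 (Proposed new method). What may go wrong: the addition–elimination of the lithium enolate at the donor-substituted acrylate may be slow, so that proton transfer erodes the enolate regiochemistry; attack may occur at the ester carbonyl instead of the acetal carbon; or the closure may go through oxygen to a 2-pyranone instead of through carbon. Fallback with known chemistry, setting out from 3 (with 5) and returning at 8: ketone 3 is trapped with LDA and Me3SiCl at −78 °C as the kinetic enol ether trimethyl{[6-(3,4-dimethoxyphenyl)hex-1-en-5-yn-2-yl]oxy}silane F1. Acrylate 5 is converted with methanol and a trace of acid into the orthoester methyl 3,3,3-trimethoxypropanoate F2. Mukaiyama-type coupling of F1 with F2 (Me3SiOTf cat., CH2Cl2, −78 °C), with loss of methanol, gives keto enoate 7, which is now isolated. Claisen cyclisation of 7 with NaOMe in MeOH in a sealed vessel at 150 °C, the conditions known for 4-methoxy-6-methyl-2-pyranone, then gives resorcinol 8.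

2. Step 6. What may go wrong: capture of the vinyl cation by the neighbouring quinone carbonyl may be followed by annulation instead of hydrolysis, or the acid may exchange or remove a quinone methoxy group. Fallback that moves the unmasking ahead of the oxidation, setting out from 8 and returning at 11: the alkyne of arene 8 is hydrated (TfOH, wet CF3CH2OH) to 3-(2,6-dihydroxy-4-methoxyphenyl)-1-(3,4-dimethoxyphenyl)propan-1-one F3. Teuber oxidation with (KSO3)2NO gives 3-[3-(3,4-dimethoxyphenyl)-3-oxopropyl]-2-hydroxy-6-methoxycyclohexa-2,5-diene-1,4-dione F4. O-methylation (MeI, K2CO3, DMF) gives 11.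

3. Step 4. What may go wrong: over-oxidation of the very electron-rich ring or competing ortho-quinone formation. Fallback that introduces the C1 oxygen through nitrogen, setting out from 8 and returning at 9: azo coupling of 8 with diazotised sulfanilic acid at pH 9 gives 4-[(E)-{2,4-dihydroxy-3-[3-(3,4-dimethoxyphenyl)prop-2-yn-1-yl]-6-methoxyphenyl}diazenyl]benzenesulfonic acid F5. Reductive cleavage with Na2S2O4 gives 4-amino-2-[3-(3,4-dimethoxyphenyl)prop-2-yn-1-yl]-5-methoxybenzene-1,3-diol F6. Oxidation with FeCl3 in aqueous HCl gives the quinone imine, which hydrolyses to hydroxyquinone 9.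

**Further compounds**

F1 | step 3 | trimethyl{[6-(3,4-dimethoxyphenyl)hex-1-en-5-yn-2-yl]oxy}silane | C=C(O[Si](C)(C)C)CCC#Cc1ccc(OC)c(OC)c1
F2 | step 3 | methyl 3,3,3-trimethoxypropanoate | COC(=O)CC(OC)(OC)OC
F3 | step 6 | 3-(2,6-dihydroxy-4-methoxyphenyl)-1-(3,4-dimethoxyphenyl)propan-1-one | COc1cc(O)c(CCC(=O)c2ccc(OC)c(OC)c2)c(O)c1
F4 | step 6 | 3-[3-(3,4-dimethoxyphenyl)-3-oxopropyl]-2-hydroxy-6-methoxycyclohexa-2,5-diene-1,4-dione | COC1=CC(=O)C(CCC(=O)c2ccc(OC)c(OC)c2)=C(O)C1=O
F5 | step 4 | 4-[(E)-{2,4-dihydroxy-3-[3-(3,4-dimethoxyphenyl)prop-2-yn-1-yl]-6-methoxyphenyl}diazenyl]benzenesulfonic acid | COc1cc(O)c(CC#Cc2ccc(OC)c(OC)c2)c(O)c1/N=N/c1ccc(cc1)S(=O)(=O)O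
F6 | step 4 | 4-amino-2-[3-(3,4-dimethoxyphenyl)prop-2-yn-1-yl]-5-methoxybenzene-1,3-diol | COc1cc(O)c(CC#Cc2ccc(OC)c(OC)c2)c(O)c1N
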